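## Retrosynthetic overview

1. The target comes from a 7-hydroxy-4-iodo peroxylactone by one tin hydride step that removes the C5–I and C2–O bonds. The γ-lactone (second ring) comes from iodolactonization of a dioxene α-hydroxy acid, which sets C4 from C3 (cis fusion).
2. The 1,2-dioxine (first ring) comes from a [4+2] cycloaddition of singlet oxygen to a (2R,3E,5E)-diene-1,2-diol. The E,E geometry fixes C3 against C6; the allylic C2 carbinol steers the face and is deoxygenated at the end.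
3. The diene comes from hydrozirconation/Negishi coupling of (R)-4-(prop-1-ynyl)dioxolane with an (E)-vinyl iodide. The dioxolane derives from (S)-glyceraldehyde acetonide, the only source of chirality; the iodide from carboalumination of 12-phenyldodec-1-yne.
4. Ring order: 3,6-dihydro-1,2-dioxine, then γ-lactone.

Assumption: (10-bromodecyl)benzene and (S)-glyceraldehyde acetonide (2,3-O-isopropylidene-L-glyceraldehyde) are taken as catalogue compounds. Locants C1–C16 in the text are those of the hexadecane chain, C1 being the lactone carbonyl carbon of the target.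

## Route

Step 1
Reactants: 1 (10-bromodecyl)benzene
Product: 2 dodec-11-yn-1-ylbenzene (12-phenyldodec-1-yne)
Conditions: LiC≡CH·H2NCH2CH2NH2 (1.5 equiv), DMSO, 15 °C to rt
Reagents that add atoms: lithium acetylide–ethylenediamine complex, [Li+].[C-]#C.NCCN
Why: SN2 alkylation of the acetylide by the unhindered primary bromide gives the terminal alkyne; no stereocentre is involved.

Step 2
Reactants: 2 dodec-11-yn-1-ylbenzene
Product: 4 [(11E)-12-iodo-11-methyldodec-11-en-1-yl]benzene, via alkenyl-AlMe2 species 3 (not isolated)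
Conditions: Me3Al (2 equiv), Cp2ZrCl2 (0.25 equiv), CH2Cl2, 0 °C to rt; then I2, THF, −30 °C to 0 °C
Reagents that add atoms: trimethylaluminium, C[Al](C)C; iodine, II
Why: Negishi zirconium-catalysed carboalumination adds Me–Al syn across the terminal alkyne with aluminium on the terminal carbon, and iodinolysis with retention gives the (E)-trisubstituted vinyl iodide that becomes the C5=C6 unit.

Step 3
Reactants: 5 (4S)-2,2-dimethyl-1,3-dioxolane-4-carbaldehyde
Product: 6 (4R)-4-ethynyl-2,2-dimethyl-1,3-dioxolane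
Conditions: dimethyl (1-diazo-2-oxopropyl)phosphonate, K2CO3, MeOH, 0 °C to rt
Reagents that add atoms: dimethyl (1-diazo-2-oxopropyl)phosphonate, CC(=O)C(=[N+]=[N-])P(=O)(OC)OC
Why: Seyferth–Gilbert homologation in its Ohira–Bestmann variant converts the aldehyde into the alkyne under conditions mild enough to leave the α-alkoxy stereocentre intact (the descriptor changes only through CIP ranking).

Step 4
Reactants: 6 (4R)-4-ethynyl-2,2-dimethyl-1,3-dioxolane
Product: 8 (4R)-2,2-dimethyl-4-(prop-1-yn-1-yl)-1,3-dioxolane, via lithium acetylide 7 (not isolated)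
Conditions: n-BuLi, THF, −78 °C; then MeI, −78 °C to rt
Reagents that add atoms: iodomethane, CI
Why: Deprotonation of the terminal alkyne and SN2 methylation of the acetylide installs the future C4 methyl group without touching the stereocentre.

Step 5
Reactants: 8 (4R)-2,2-dimethyl-4-(prop-1-yn-1-yl)-1,3-dioxolane; 4 [(11E)-12-iodo-11-methyldodec-11-en-1-yl]benzene
Product: 11 (4R)-4-[(1E,3E)-2,4-dimethyl-14-phenyltetradeca-1,3-dien-1-yl]-2,2-dimethyl-1,3-dioxolane, via alkenyl-ZrCp2Cl species 9 (not isolated), via alkenyl-ZnCl species 10 (not isolated)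
Conditions: Cp2Zr(H)Cl (1.6 equiv), THF, rt to 40 °C; ZnCl2, THF, 0 °C; then 4, Pd(PPh3)4 (5 mol %), rt
Reagents that add atoms: none
Why: Hydrozirconation adds H–Zr syn with zirconium on the less hindered methyl-bearing carbon, and transmetalation to zinc followed by Negishi cross-coupling (zerovalent palladium, retention at both sp2 carbons) gives the (E,E)-diene.

Step 6
Reactants: 11 (4R)-4-[(1E,3E)-2,4-dimethyl-14-phenyltetradeca-1,3-dien-1-yl]-2,2-dimethyl-1,3-dioxolane
Product: 12 (2R,3E,5E)-4,6-dimethyl-16-phenylhexadeca-3,5-diene-1,2-diol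
Conditions: pyridinium p-toluenesulfonate (0.3 equiv), MeOH, 45 °C
Reagents that add atoms: none
Why: Acid-catalysed transacetalisation to methanol removes the isopropylidene group under conditions too mild to ionise the dienylic C2–O bond, so C2 is unchanged.

Step 7
Reactants: 12 (2R,3E,5E)-4,6-dimethyl-16-phenylhexadeca-3,5-diene-1,2-diol
Product: 13 (1S)-1-[(3S,6S)-4,6-dimethyl-6-(10-phenyldecyl)-3,6-dihydro-1,2-dioxin-3-yl]ethane-1,2-diol
Conditions: O2, tetraphenylporphyrin (1 mol %), visible light, CH2Cl2, −40 °C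
Reagents that add atoms: oxygen, O=O
Why: The suprafacial [4+2] cycloaddition (Diels–Alder type) of singlet oxygen to the s-cis (3E,5E)-diene puts the C3 side chain and the C6 phenyldecyl chain cis on the new ring, and the face is chosen by the (2R)-carbinol, whose C–H lies in the diene plane to avoid A(1,3) strain with the C4 methyl so that its hydroxyl hydrogen-bonds the incoming oxygen and delivers it to its own face, giving (3S,6S).

Step 8
Reactants: 13 (1S)-1-[(3S,6S)-4,6-dimethyl-6-(10-phenyldecyl)-3,6-dihydro-1,2-dioxin-3-yl]ethane-1,2-diol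
Product: 15 (2R)-2-[(3S,6S)-4,6-dimethyl-6-(10-phenyldecyl)-3,6-dihydro-1,2-dioxin-3-yl]-2-hydroxyacetic acid, via α-hydroxy aldehyde 14 (not isolated)
Conditions: TEMPO (10 mol %), NaOCl (5 mol %), NaClO2 (2.5 equiv), MeCN/phosphate buffer pH 6.8, rt
Reagents that add atoms: sodium chlorite (NaClO2), [Na+].[O-]Cl=O
Why: TEMPO-mediated oxidation with chlorite as terminal oxidant takes the primary alcohol of the 1,2-diol to the acid at near-neutral pH, where the secondary carbinol, the trisubstituted alkene and the dialkyl peroxide survive.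

Step 9
Reactants: 15 (2R)-2-[(3S,6S)-4,6-dimethyl-6-(10-phenyldecyl)-3,6-dihydro-1,2-dioxin-3-yl]-2-hydroxyacetic acid
Product: 16 (3S,4R,4aS,7R,7aR)-7-hydroxy-4-iodo-3,4a-dimethyl-3-(10-phenyldecyl)-3,4,4a,7a-tetrahydrofuro[3,2-c][1,2]dioxin-6(7H)-one
Conditions: I2 (3 equiv), NaHCO3, CH2Cl2/H2O, 0 °C, dark
Reagents that add atoms: iodine, II
Why: In this iodolactonization the iodonium ion on C4=C5 is opened 5-exo at the tertiary C4 by the carboxylate, which can only reach from the face carrying the C3 side chain, so the γ-lactone is cis-fused (C4 set by C3) and iodine sits trans on C5.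

Step 10
Reactants: 16 (3S,4R,4aS,7R,7aR)-7-hydroxy-4-iodo-3,4a-dimethyl-3-(10-phenyldecyl)-3,4,4a,7a-tetrahydrofuro[3,2-c][1,2]dioxin-6(7H)-one
Product: 17 O-[(3S,4R,4aS,7R,7aR)-4-iodo-3,4a-dimethyl-6-oxo-3-(10-phenyldecyl)hexahydrofuro[3,2-c][1,2]dioxin-7-yl] O-phenyl carbonothioate
Conditions: PhOC(S)Cl (1.5 equiv), pyridine, DMAP (0.1 equiv), CH2Cl2, 0 °C
Reagents that add atoms: O-phenyl chlorothionoformate, ClC(=S)Oc1ccccc1
Why: Acylation of the secondary α-hydroxyl gives the radical-labile thionocarbonate under conditions too weakly basic to trigger Kornblum–DeLaMare cleavage of the peroxide.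

Step 11
Reactants: 17 O-[(3S,4R,4aS,7R,7aR)-4-iodo-3,4a-dimethyl-6-oxo-3-(10-phenyldecyl)hexahydrofuro[3,2-c][1,2]dioxin-7-yl] O-phenyl carbonothioate
Product: 19 (3S,4aR,7aR)-3,4a-dimethyl-3-(10-phenyldecyl)-3,4,4a,7a-tetrahydrofuro[3,2-c][1,2]dioxin-6(7H)-one, via deiodinated thionocarbonate 18 (not isolated)
Conditions: n-Bu3SnH (4 equiv, 0.5 M), Et3B (0.3 equiv), trace air, toluene, 0 °C to rt
Reagents that add atoms: none
Why: In one radical chain (deiodination plus Barton–McCombie deoxygenation) the stannyl radical abstracts iodine at C5 and, by addition to C=S and β-scission, cleaves the C2–O bond, and at high stannane concentration the C5 and α-carbonyl C2 radicals are reduced before they can attack the O–O bond, leaving the ring stereocentres at C3, C4 and C6 untouched.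

## Compound list

1 | (10-bromodecyl)benzene | BrCCCCCCCCCCc1ccccc1 | starting material
2 | dodec-11-yn-1-ylbenzene | C#CCCCCCCCCCCc1ccccc1 | intermediate
3 | dimethyl[(1E)-2-methyl-12-phenyldodec-1-en-1-yl]alane | C[Al](C)/C=C(C)/CCCCCCCCCCc1ccccc1 | intermediate
4 | [(11E)-12-iodo-11-methyldodec-11-en-1-yl]benzene | I/C=C(C)/CCCCCCCCCCc1ccccc1 | intermediate
5 | (4S)-2,2-dimethyl-1,3-dioxolane-4-carbaldehyde | CC1(C)OC[C@H](O1)C=O | starting material
6 | (4R)-4-ethynyl-2,2-dimethyl-1,3-dioxolane | CC1(C)OC[C@H](O1)C#C | intermediate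
7 | {[(4R)-2,2-dimethyl-1,3-dioxolan-4-yl]ethynyl}lithium | CC1(C)OC[C@H](O1)C#C[Li] | intermediate
8 | (4R)-2,2-dimethyl-4-(prop-1-yn-1-yl)-1,3-dioxolane | CC1(C)OC[C@H](O1)C#CC | intermediate
9 | chlorobis(cyclopentadienyl){(1E)-1-[(4R)-2,2-dimethyl-1,3-dioxolan-4-yl]prop-1-en-2-yl}zirconium | CC1(C)OC[C@H](O1)/C=C(C)/[Zr](Cl)(C2C=CC=C2)C3C=CC=C3 | intermediate
10 | chloro{(1E)-1-[(4R)-2,2-dimethyl-1,3-dioxolan-4-yl]prop-1-en-2-yl}zinc | CC1(C)OC[C@H](O1)/C=C(C)/[Zn]Cl | intermediate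
11 | (4R)-4-[(1E,3E)-2,4-dimethyl-14-phenyltetradeca-1,3-dien-1-yl]-2,2-dimethyl-1,3-dioxolane | CC1(C)OC[C@H](O1)/C=C(C)/C=C(C)/CCCCCCCCCCc2ccccc2 | intermediate
12 | (2R,3E,5E)-4,6-dimethyl-16-phenylhexadeca-3,5-diene-1,2-diol | OC[C@H](O)/C=C(C)/C=C(C)/CCCCCCCCCCc1ccccc1 | intermediate
13 | (1S)-1-[(3S,6S)-4,6-dimethyl-6-(10-phenyldecyl)-3,6-dihydro-1,2-dioxin-3-yl]ethane-1,2-diol | C[C@]1(CCCCCCCCCCc2ccccc2)C=C(C)[C@H](OO1)[C@@H](O)CO | intermediate
14 | (2R)-2-[(3S,6S)-4,6-dimethyl-6-(10-phenyldecyl)-3,6-dihydro-1,2-dioxin-3-yl]-2-hydroxyacetaldehyde | C[C@]1(CCCCCCCCCCc2ccccc2)C=C(C)[C@H](OO1)[C@@H](O)C=O | intermediate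
15 | (2R)-2-[(3S,6S)-4,6-dimethyl-6-(10-phenyldecyl)-3,6-dihydro-1,2-dioxin-3-yl]-2-hydroxyacetic acid | C[C@]1(CCCCCCCCCCc2ccccc2)C=C(C)[C@H](OO1)[C@@H](O)C(O)=O | intermediate
16 | (3S,4R,4aS,7R,7aR)-7-hydroxy-4-iodo-3,4a-dimethyl-3-(10-phenyldecyl)-3,4,4a,7a-tetrahydrofuro[3,2-c][1,2]dioxin-6(7H)-one | C[C@]1(CCCCCCCCCCc3ccccc3)[C@H](I)[C@@]2(C)OC(=O)[C@H](O)[C@H]2OO1 | intermediate
17 | O-[(3S,4R,4aS,7R,7aR)-4-iodo-3,4a-dimethyl-6-oxo-3-(10-phenyldecyl)hexahydrofuro[3,2-c][1,2]dioxin-7-yl] O-phenyl carbonothioate | C[C@]1(CCCCCCCCCCc3ccccc3)[C@H](I)[C@@]2(C)OC(=O)[C@H](OC(=S)Oc4ccccc4)[C@H]2OO1 | intermediate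
18 | O-[(3S,4aR,7R,7aR)-3,4a-dimethyl-6-oxo-3-(10-phenyldecyl)hexahydrofuro[3,2-c][1,2]dioxin-7-yl] O-phenyl carbonothioate | C[C@]1(CCCCCCCCCCc3ccccc3)C[C@@]2(C)OC(=O)[C@H](OC(=S)Oc4ccccc4)[C@H]2OO1 | intermediate
19 | (3S,4aR,7aR)-3,4a-dimethyl-3-(10-phenyldecyl)-3,4,4a,7a-tetrahydrofuro[3,2-c][1,2]dioxin-6(7H)-one | C[C@]1(CCCCCCCCCCc2ccccc2)C[C@@]2(C)OC(=O)C[C@H]2OO1 | target

## Step count and risks

Total step count: 11.
Longest linear sequence: 9 steps (5 to 19 through steps 3–11; equally 1 to 19 through steps 1, 2 and 5–11).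

**Step 7 (singlet-oxygen cycloaddition).** This is the least precedented step. Ene hydroperoxides can compete with the [4+2] adduct, and the primary hydroxyl may blur the face selection by the allylic one. The fallback sets out from 12. Selective silylation of the primary hydroxyl (TBSCl, imidazole, CH2Cl2, −20 °C) gives the primary silyl ether F1, in which the allylic hydroxyl is the only hydrogen-bond donor. Photooxygenation of F1 under the conditions of step 7 gives the silylated dioxene F2. HF·pyridine in THF at 0 °C removes the silyl group without base and the route is rejoined at 13.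

**Step 8 (diol to α-hydroxy acid).** Glycol cleavage or hypochlorite attack on the ring alkene may compete. The fallback sets out from 13 and replaces the chemoselective oxidation by hydroxyl differentiation. TBSOTf and 2,6-lutidine (CH2Cl2, −78 °C) give the bis-silyl ether F3. HF·pyridine buffered with pyridine (THF, 0 °C) frees only the primary position to give the primary alcohol F4. TEMPO with PhI(OAc)2 in MeCN/H2O takes F4 through the silyloxy aldehyde F5 (not isolated) to the silyloxy acid F6. Iodolactonization (I2, NaHCO3) gives the silyloxy iodolactone F7, and HF·pyridine in THF rejoins the route at 16.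

**Step 11 (double radical reduction).** The peroxide may not survive the combined excess of stannane, or the C2 radical may fragment. The fallback sets out from 16 and separates the two events, removing the C2 oxygen ionically. One equivalent of n-Bu3SnH with AIBN (benzene, 60 °C) removes only the C5 iodine to give the hydroxy lactone F8. Tf2O and pyridine (CH2Cl2, −30 °C) give the triflate F9. SN2 displacement of the α-carbonyl triflate by hydride from n-Bu4NBH4 (CH2Cl2, 0 °C) rejoins the route at 19.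

## Further compounds

F1 | step 7 | (2R,3E,5E)-1-[(tert-butyldimethylsilyl)oxy]-4,6-dimethyl-16-phenylhexadeca-3,5-dien-2-ol | CC(C)(C)[Si](C)(C)OC[C@H](O)/C=C(C)/C=C(C)/CCCCCCCCCCc1ccccc1
F2 | step 7 | (1S)-2-[(tert-butyldimethylsilyl)oxy]-1-[(3S,6S)-4,6-dimethyl-6-(10-phenyldecyl)-3,6-dihydro-1,2-dioxin-3-yl]ethan-1-ol | C[C@]1(CCCCCCCCCCc2ccccc2)C=C(C)[C@H](OO1)[C@@H](O)CO[Si](C)(C)C(C)(C)C
F3 | step 8 | (3S,6S)-3-[(1S)-1,2-bis[(tert-butyldimethylsilyl)oxy]ethyl]-4,6-dimethyl-6-(10-phenyldecyl)-3,6-dihydro-1,2-dioxine | C[C@]1(CCCCCCCCCCc2ccccc2)C=C(C)[C@H](OO1)[C@@H](O[Si](C)(C)C(C)(C)C)CO[Si](C)(C)C(C)(C)C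
F4 | step 8 | (2S)-2-[(tert-butyldimethylsilyl)oxy]-2-[(3S,6S)-4,6-dimethyl-6-(10-phenyldecyl)-3,6-dihydro-1,2-dioxin-3-yl]ethan-1-ol | C[C@]1(CCCCCCCCCCc2ccccc2)C=C(C)[C@H](OO1)[C@@H](O[Si](C)(C)C(C)(C)C)CO
F5 | step 8 | (2R)-2-[(tert-butyldimethylsilyl)oxy]-2-[(3S,6S)-4,6-dimethyl-6-(10-phenyldecyl)-3,6-dihydro-1,2-dioxin-3-yl]acetaldehyde | C[C@]1(CCCCCCCCCCc2ccccc2)C=C(C)[C@H](OO1)[C@@H](O[Si](C)(C)C(C)(C)C)C=O
F6 | step 8 | (2R)-2-[(tert-butyldimethylsilyl)oxy]-2-[(3S,6S)-4,6-dimethyl-6-(10-phenyldecyl)-3,6-dihydro-1,2-dioxin-3-yl]acetic acid | C[C@]1(CCCCCCCCCCc2ccccc2)C=C(C)[C@H](OO1)[C@@H](O[Si](C)(C)C(C)(C)C)C(O)=O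
F7 | step 8 | (3S,4R,4aS,7R,7aR)-7-[(tert-butyldimethylsilyl)oxy]-4-iodo-3,4a-dimethyl-3-(10-phenyldecyl)-3,4,4a,7a-tetrahydrofuro[3,2-c][1,2]dioxin-6(7H)-one | C[C@]1(CCCCCCCCCCc3ccccc3)[C@H](I)[C@@]2(C)OC(=O)[C@H](O[Si](C)(C)C(C)(C)C)[C@H]2OO1
F8 | step 11 | (3S,4aR,7R,7aR)-7-hydroxy-3,4a-dimethyl-3-(10-phenyldecyl)-3,4,4a,7a-tetrahydrofuro[3,2-c][1,2]dioxin-6(7H)-one | C[C@]1(CCCCCCCCCCc3ccccc3)C[C@@]2(C)OC(=O)[C@H](O)[C@H]2OO1
F9 | step 11 | (3S,4aR,7R,7aR)-3,4a-dimethyl-6-oxo-3-(10-phenyldecyl)hexahydrofuro[3,2-c][1,2]dioxin-7-yl trifluoromethanesulfonate | C[C@]1(CCCCCCCCCCc3ccccc3)C[C@@]2(C)OC(=O)[C@H](OS(=O)(=O)C(F)(F)F)[C@H]2OO1
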